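**Strategy.** The oxolane ring is closed last, by oxidative ring-opening of a C2-symmetric trans-1,2-bis(hydroxymethyl)-3,4-diarylcyclobutane (a ferulic acid photodimer, one CH2OH masked as acetate). One-electron oxidation of a phenol cleaves the bis-benzylic cyclobutane bond to a bis(p-quinone methide); the free CH2OH closes the oxolane (O1–C2 bond) and water adds to the second quinone methide. The step exploits that oxolane C2 and the exocyclic carbinol carbon both lie para to a phenolic OH of a guaiacyl ring, and that oxolane C3 and C4 are the two retained cyclobutane stereocentres. Precursor: the cyclobutane monoacetate, assembled by a chiral-tether-controlled [2+2] photodimerisation.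

Key step: step 5

Assumption: one enantiomer of the threitol tether is taken to favour the (1R,2R)-cyclobutane, on the argument that both trans ring fusions of the C2-symmetric ten-membered bis-lactone are coupled in screw sense.

**Step 1**
Reactants: 1 (E)-3-(4-acetoxy-3-methoxyphenyl)prop-2-enoic acid (O-acetylferulic acid, 2.1 equiv); 2 trans-2,2-dimethyl-1,3-dioxolane-4,5-dimethanol (2,3-O-isopropylidenethreitol), as whichever enantiomer delivers the (1R,2R)-cyclobutane
Product: 3 (trans-2,2-dimethyl-1,3-dioxolane-4,5-diyl)bis(methylene) bis[(E)-3-(4-acetoxy-3-methoxyphenyl)prop-2-enoate]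
Conditions: DCC (2.2 equiv), DMAP (cat.), CH2Cl2, 0 °C to rt
Reagents that add atoms: none
Why: Steglich esterification of both primary hydroxyls via the DMAP acylpyridinium; no stereocentre is touched and the aryl acetates survive the neutral conditions.

**Step 2**
Reactants: 3 bis-cinnamate of the threitol acetonide
Product: 4 cyclic diester of (1R,2R,3S,4S)-3,4-bis(4-acetoxy-3-methoxyphenyl)cyclobutane-1,2-dicarboxylic acid with diol 2 (ten-membered bis-lactone, trans-fused to the cyclobutane and to the dioxolane)
Conditions: [Ir(dF(CF3)ppy)2(dtbbpy)]PF6 (1 mol%), MeCN (5 mM), blue LEDs (450 nm), N2, rt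
Reagents that add atoms: none
Why: Intramolecular triplet-sensitised [2+2] photocycloaddition (energy transfer to a cinnamoyl unit), in which the tether enforces head-to-head union through a 1,4-bis(benzylic) diradical, the 1,4-diol span should bridge only a trans-1,2-diester and the chosen dioxolane enantiomer should select the (1R,2R) screw sense, while diradical closure places the aryl groups trans (their configuration is erased in step 5, so epimers at those carbons converge).

**Step 3**
Reactants: 4 cyclobutane bis-lactone
Product: 5 [(1R,2R,3S,4S)-3,4-bis(4-hydroxy-3-methoxyphenyl)cyclobutane-1,2-diyl]dimethanol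
Conditions: LiAlH4 (excess), THF, 0 °C to rt; aqueous Rochelle salt, pH 6 work-up
Reagents that add atoms: none
Why: Hydride reduction of esters converts both lactone carbonyls into CH2OH, releases the tether diol 2 for recovery and cleaves both aryl acetates; the ring stereocentres are not affected.

**Step 4**
Reactants: 5 cyclobutane diol bis-phenol
Product: 6 [(1R,2R,3S,4S)-2-(hydroxymethyl)-3,4-bis(4-hydroxy-3-methoxyphenyl)cyclobutyl]methyl acetate
Conditions: Candida antarctica lipase B (immobilised), vinyl acetate (1.5 equiv), THF, 30 °C, stopped at the monoacetate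
Reagents that add atoms: vinyl acetate, C=COC(C)=O
Why: Lipase-catalysed transesterification with an enol ester acylates primary aliphatic hydroxyls in preference to phenols, and because the two CH2OH groups are homotopic (C2 axis) a single monoacetate should result.

**Step 5**
Reactants: 6 cyclobutane monoacetate
Product: 9 [(2S,3R,4R)-4-[(R)-hydroxy(4-hydroxy-3-methoxyphenyl)methyl]-2-(4-hydroxy-3-methoxyphenyl)oxolan-3-yl]methyl acetate, via open-chain bis(quinone methide) 7 (not isolated), via oxolanyl quinone methide 8 (not isolated)
Conditions: FeCl3·6H2O (2.2 equiv), acetone/H2O 9:1, N2, 0 °C to rt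
Reagents that add atoms: water, O
Why: FeCl3 (trivalent iron) oxidises a guaiacyl phenol to its phenoxyl radical, whose spin density at the para carbon triggers β-scission of the strained bis-benzylic C3–C4 cyclobutane bond; a second electron transfer and loss of two protons give the open-chain bis(p-quinone methide) 7 with the two CH2O-bearing stereocentres untouched. The closest known reaction type is the oxidative ring-opening of 1,2-diarylcyclobutanes followed by oxa-1,6-addition of a pendant alcohol to a p-quinone methide, the intermediate of biomimetic lignan coupling. The free CH2OH can reach only the quinone methide carbon attached to the neighbouring backbone carbon and closes the oxolane by 5-exo-trig attack (the alternative is an oxetane), rearomatising one ring to give 8. Oxolane C2 should be set trans to the C3 CH2OAc group because, in the A(1,3)-minimised conformer with the allylic C–H eclipsing the exocyclic C=C, the tethered oxygen attacks the face anti to CH2OAc, and reversible reopening under the Lewis acid would lead to the same thermodynamic trans product. The exocyclic carbinol carbon should be set R by water adding to the remaining quinone methide of 8, again in its A(1,3)-minimised conformer, from the face of the ring CH2 (C5) and anti to the more substituted C3 with its cis CH2OAc group. The selectivity needed is hydration in place of a second cyclisation to the furofuran, and the acetate secures it, since its carbonyl could participate only through a seven-membered ring.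

**Step 6**
Reactants: 9 hydroxy acetate
Product: 10 [(2S,3R,4R)-4-[(R)-hydroxy(4-hydroxy-3-methoxyphenyl)methyl]-2-(4-hydroxy-3-methoxyphenyl)oxolan-3-yl]methanol
Conditions: K2CO3 (0.2 equiv), MeOH, rt; NH4Cl quench
Reagents that add atoms: none
Why: Base-catalysed methanolysis (Zemplén-type transesterification) of the primary acetate at room temperature should be too mild to ionise the p-hydroxybenzylic C–O bonds, so no stereocentre is affected.

**Compound list**
1 | (E)-3-(4-acetoxy-3-methoxyphenyl)prop-2-enoic acid (O-acetylferulic acid) | CC(=O)Oc1ccc(/C=C/C(=O)O)cc1OC | starting material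
2 | trans-2,2-dimethyl-1,3-dioxolane-4,5-dimethanol (structures 2–4 do not show its hand) | CC1(C)OC(CO)C(CO)O1 | starting material
3 | (trans-2,2-dimethyl-1,3-dioxolane-4,5-diyl)bis(methylene) bis[(E)-3-(4-acetoxy-3-methoxyphenyl)prop-2-enoate] | CC(=O)Oc1ccc(/C=C/C(=O)OCC2OC(C)(C)OC2COC(=O)/C=C/c2ccc(OC(C)=O)c(OC)c2)cc1OC | intermediate
4 | cyclic diester of (1R,2R,3S,4S)-3,4-bis(4-acetoxy-3-methoxyphenyl)cyclobutane-1,2-dicarboxylic acid with diol 2 | O=C1OCC2OC(C)(C)OC2COC(=O)[C@H]3[C@H]1[C@@H](c1ccc(OC(C)=O)c(OC)c1)[C@@H]3c1ccc(OC(C)=O)c(OC)c1 | intermediate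
5 | [(1R,2R,3S,4S)-3,4-bis(4-hydroxy-3-methoxyphenyl)cyclobutane-1,2-diyl]dimethanol | OC[C@H]1[C@H](CO)[C@@H](c2ccc(O)c(OC)c2)[C@@H]1c1ccc(O)c(OC)c1 | intermediate
6 | [(1R,2R,3S,4S)-2-(hydroxymethyl)-3,4-bis(4-hydroxy-3-methoxyphenyl)cyclobutyl]methyl acetate | CC(=O)OC[C@H]1[C@H](CO)[C@@H](c2ccc(O)c(OC)c2)[C@@H]1c1ccc(O)c(OC)c1 | intermediate
7 | (2R,3R)-3-(hydroxymethyl)-4-(3-methoxy-4-oxocyclohexa-2,5-dien-1-ylidene)-2-[(3-methoxy-4-oxocyclohexa-2,5-dien-1-ylidene)methyl]butyl acetate | CC(=O)OC[C@H](C=C1C=CC(=O)C(OC)=C1)[C@H](CO)C=C1C=CC(=O)C(OC)=C1 | intermediate (not isolated)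
8 | [(2S,3R,4R)-2-(4-hydroxy-3-methoxyphenyl)-4-[(3-methoxy-4-oxocyclohexa-2,5-dien-1-ylidene)methyl]oxolan-3-yl]methyl acetate | COc1cc([C@H]2OC[C@H](C=C3C=CC(=O)C(OC)=C3)[C@@H]2COC(C)=O)ccc1O | intermediate (not isolated)
9 | [(2S,3R,4R)-4-[(R)-hydroxy(4-hydroxy-3-methoxyphenyl)methyl]-2-(4-hydroxy-3-methoxyphenyl)oxolan-3-yl]methyl acetate | COc1cc([C@H]2OC[C@H]([C@@H](O)c3ccc(O)c(OC)c3)[C@@H]2COC(C)=O)ccc1O | intermediate
10 | [(2S,3R,4R)-4-[(R)-hydroxy(4-hydroxy-3-methoxyphenyl)methyl]-2-(4-hydroxy-3-methoxyphenyl)oxolan-3-yl]methanol | COc1cc([C@H]2OC[C@H]([C@@H](O)c3ccc(O)c(OC)c3)[C@@H]2CO)ccc1O | target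

Total step count: 6. Longest linear sequence: 6 steps (1 to 10).

**Steps most likely to fail**

Step 5. The hydration of the second quinone methide may show poor facial selectivity, or the carbinol may epimerise by acid-mediated reversible quinone methide formation, so that 9 is obtained mixed with its epimer at the exocyclic carbinol carbon. The fallback sets out from this mixture of 9 and sets the carbinol by catalyst control instead. Oxidation of the benzylic alcohol with activated MnO2 in acetone should give the aryl ketone [(2S,3R,4R)-4-(4-hydroxy-3-methoxybenzoyl)-2-(4-hydroxy-3-methoxyphenyl)oxolan-3-yl]methyl acetate F1. Noyori asymmetric transfer hydrogenation with RuCl(p-cymene)[(R,R)-TsDPEN] in HCO2H/Et3N should then return the (R)-carbinol, coming back to the route at 9. The catalyst enantiomer is chosen by analogy with simple aryl alkyl ketones, and catalyst control is relied on because Felkin-type hydride delivery would favour the epimer.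

Step 2. The first C–C bond may form with low facial selectivity, or intermolecular oligomerisation may compete with closure of the ten-membered ring. The fallback sets out from 1 and replaces auxiliary control by resolution. Esterification of 1 (MeOH, DCC, DMAP) gives methyl (E)-3-(4-acetoxy-3-methoxyphenyl)prop-2-enoate F2. Intermolecular sensitised head-to-head dimerisation at high concentration with the same iridium photocatalyst should give racemic dimethyl (1R*,2R*,3S*,4S*)-3,4-bis(4-acetoxy-3-methoxyphenyl)cyclobutane-1,2-dicarboxylate F3. LiAlH4 reduction then gives the racemic all-trans diol F4, which is resolved by preparative chromatography on a chiral stationary phase, coming back to the route at 5.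

Step 4. Over-acylation to the diacetate, acylation of a phenol, or slow acceptance of the hindered neopentyl-like alcohol by the enzyme may erode the yield of monoacetate. The fallback sets out from 5 and desymmetrises through a ring. Trimethyl orthoacetate with catalytic pyridinium p-toluenesulfonate should convert the 1,4-diol into the cyclic methyl orthoacetate of diol 5 (2-methoxy-2-methyl-1,3-dioxepane trans-fused to the diarylcyclobutane) F5. Its mild aqueous acetic acid hydrolysis can open to one monoacetate only, coming back to the route at 6.

**Further compounds**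
F1 | step 5 | [(2S,3R,4R)-4-(4-hydroxy-3-methoxybenzoyl)-2-(4-hydroxy-3-methoxyphenyl)oxolan-3-yl]methyl acetate | COc1cc([C@H]2OC[C@H](C(=O)c3ccc(O)c(OC)c3)[C@@H]2COC(C)=O)ccc1O
F2 | step 2 | methyl (E)-3-(4-acetoxy-3-methoxyphenyl)prop-2-enoate | COC(=O)/C=C/c1ccc(OC(C)=O)c(OC)c1
F3 | step 2 | racemic dimethyl (1R*,2R*,3S*,4S*)-3,4-bis(4-acetoxy-3-methoxyphenyl)cyclobutane-1,2-dicarboxylate (one enantiomer drawn) | COC(=O)[C@H]1[C@H](C(=O)OC)[C@@H](c2ccc(OC(C)=O)c(OC)c2)[C@@H]1c1ccc(OC(C)=O)c(OC)c1
F4 | step 2 | racemic all-trans [3,4-bis(4-hydroxy-3-methoxyphenyl)cyclobutane-1,2-diyl]dimethanol (5 together with its (1S,2S,3R,4R) enantiomer; the enantiomer is drawn) | OC[C@@H]1[C@@H](CO)[C@H](c2ccc(O)c(OC)c2)[C@H]1c1ccc(O)c(OC)c1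
F5 | step 4 | cyclic methyl orthoacetate of diol 5 (2-methoxy-2-methyl-1,3-dioxepane trans-fused to the diarylcyclobutane) | COC1(C)OC[C@H]2[C@H](CO1)[C@@H](c1ccc(O)c(OC)c1)[C@@H]2c1ccc(O)c(OC)c1
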